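The plan cuts the C1–C2 bond of the cyclohexene ring. Quaternary C1 (methyl, styryl) sits next to aryl-bearing C2, which is allylic to the C3=C4 alkene. If the C1 styryl arm is read as CO2H, this array is a γ,δ-unsaturated acid, the signature of an Ireland–Claisen rearrangement. The precursor is a 3,6-dimethyl-δ-lactone carrying an (E)-coumarinylvinyl group on C6, whose single controlling stereocentre is the carbinol carbon of (R)-linalool. In one operation the rearrangement transposes the lactone ring into the carbocycle, forms C1–C2, sets both stereocentres and places the alkene. One iodocoumarin, used in two Heck couplings, delivers both aryl units.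

Key step: step 9

Remark on the chemistry: natural (R)-(−)-linalool of high enantiomeric purity is assumed, and a lot that falls short can be corrected by crystallising the rearranged carboxylic acid as its 1-phenylethylammonium salt; cyclohexene atoms are numbered C1 (quaternary), C2 (aryl-bearing), C3=C4 (methyl on C4), C5, C6.

Step 1
Reactants: 1 (R)-(−)-linalool
Product: 3 (5R)-5-methyl-5-vinyltetrahydrofuran-2-ol as anomer mixture, via hydroxy aldehyde 2 (not isolated)
Conditions: O3 (1.0 equiv, Sudan Red 7B endpoint), CH2Cl2, −78 °C; then Me2S, −78 °C to rt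
Reagents that add atoms: ozone, [O-][O+]=O
Why: Chemoselective ozonolysis, in which electrophilic ozone attacks the electron-rich trisubstituted alkene far faster than the monosubstituted vinyl group, so one equivalent with reductive work-up should give 2, which closes to the five-membered lactol without touching the carbinol stereocentre.

Step 2
Reactants: 3 (5R)-5-methyl-5-vinyltetrahydrofuran-2-ol
Product: 4 (3R)-7-methoxy-3-methylhepta-1,6-dien-3-ol (E/Z mixture at the enol ether)
Conditions: MeOCH2PPh3Cl (3.0 equiv), KOtBu (2.9 equiv), THF, 0 °C; then 3, 0 °C to rt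
Reagents that add atoms: (methoxymethyl)triphenylphosphonium chloride, COC[P+](c1ccccc1)(c1ccccc1)c1ccccc1.[Cl-]
Why: Wittig olefination of the open-chain tautomer of the lactol, where the first equivalent of ylide only deprotonates the hydroxyl, the excess turns the aldehyde into the methyl enol ether (one-carbon homologation), and the basic medium is harmless to the tertiary allylic alcohol.

Step 3
Reactants: 4 (3R)-7-methoxy-3-methylhepta-1,6-dien-3-ol
Product: 6 (6R)-6-methyl-6-vinyltetrahydropyran-2-ol as anomer mixture, via hydroxy aldehyde 5 (not isolated)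
Conditions: pyridinium p-toluenesulfonate (0.1 equiv), THF–H2O, 40 °C; NaHCO3 quench
Reagents that add atoms: water, O
Why: Enol ether hydrolysis, which works because the enol ether is protonated on carbon far faster than a tertiary allylic alcohol ionises, so a weak buffered acid should release 5, which the tertiary hydroxyl captures as the six-membered lactol.

Step 4
Reactants: 6 (6R)-6-methyl-6-vinyltetrahydropyran-2-ol
Product: 7 (R)-6-methyl-6-vinyltetrahydropyran-2-one
Conditions: TEMPO (2,2,6,6-tetramethylpiperidin-1-oxyl, 0.1 equiv), PhI(OAc)2 (1.2 equiv), CH2Cl2, rt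
Reagents that add atoms: none
Why: Oxoammonium (TEMPO) oxidation of the lactol to the δ-lactone under nearly neutral conditions, which spares the vinyl group and avoids the oxidative allylic transposition that chromium oxidants cause with tertiary allylic alcohols.

Step 5
Reactants: 7 (R)-6-methyl-6-vinyltetrahydropyran-2-one
Product: 9 (6R)-3,6-dimethyl-6-vinyltetrahydropyran-2-one (C3 epimer mixture), via lithium enolate 8 (not isolated)
Conditions: LiNiPr2 (1.1 equiv), THF, −78 °C; MeI (3 equiv), DMPU, −78 to −40 °C
Reagents that add atoms: iodomethane, CI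
Why: Kinetic lactone enolate alkylation (SN2 on MeI), kept cold enough that 8 does not rearrange through its own C6 vinyl group, and the new C3 centre needs no control because step 9 planarises it.

Step 6
Reactants: 10 2-hydroxy-4,6-dimethoxybenzaldehyde
Product: 11 2-hydroxy-3-iodo-4,6-dimethoxybenzaldehyde
Conditions: N-iodosuccinimide (1.0 equiv), CF3CO2H (0.1 equiv), MeCN, 0 °C to rt, dark
Reagents that add atoms: N-iodosuccinimide, O=C1CCC(=O)N1I
Why: Electrophilic aromatic iodination, expected at C3 because both free positions are activated by all three oxygens but C3 is flanked by the small chelated hydroxyl while C5 lies between two methoxy groups (the position is to be confirmed by HMBC and NOE before going on).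

Step 7
Reactants: 11 2-hydroxy-3-iodo-4,6-dimethoxybenzaldehyde
Product: 13 8-iodo-5,7-dimethoxycoumarin, via ester ylide 12 (not isolated)
Conditions: Ph3P=C=C=O (1.2 equiv), toluene, reflux
Reagents that add atoms: (triphenylphosphoranylidene)ketene, O=C=C=P(c1ccccc1)(c1ccccc1)c1ccccc1
Why: Addition–intramolecular Wittig domino, in which the phenol adds across the cumulated ylide to give 12 and its stabilised ylide carbon olefinates the neighbouring formyl group, the six-membered ring enforcing the cis alkene of the pyranone at a temperature the electron-rich C–I bond should tolerate.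

Step 8
Reactants: 9 (6R)-3,6-dimethyl-6-vinyltetrahydropyran-2-one; 13 8-iodo-5,7-dimethoxycoumarin
Product: 14 (6R)-6-[(E)-2-(5,7-dimethoxy-2-oxo-2H-chromen-8-yl)ethenyl]-3,6-dimethyltetrahydropyran-2-one (C3 epimer mixture)
Conditions: Pd(OAc)2 (10 mol %), Ag2CO3 (1.0 equiv), toluene with a little DMF, 70 °C, dark; purification on Et3N-deactivated silica
Reagents that add atoms: none
Why: Mizoroki–Heck arylation under ligand-free, silver-buffered conditions of the kind known to arylate allylic esters with the acyloxy group retained, where aryl adds to the vinyl terminus, quaternary C6 leaves only benzylic β-hydrogens so syn elimination gives the E-styryl, and Ag2CO3 removes iodide and acid while excess aryl iodide keeps zerovalent palladium from ionising the allylic lactone.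

Step 9
Reactants: 14 (6R)-6-[(E)-2-(5,7-dimethoxy-2-oxo-2H-chromen-8-yl)ethenyl]-3,6-dimethyltetrahydropyran-2-one
Product: 17 (1S,2S)-2-(5,7-dimethoxy-2-oxo-2H-chromen-8-yl)-1,4-dimethylcyclohex-3-ene-1-carboxylic acid, via silyl ketene acetal 15 (not isolated), via trimethylsilyl ester 16 (not isolated)
Conditions: Me3SiCl and Et3N (3 equiv each), toluene–THF, −78 °C; LiN(SiMe3)2 (1.3 equiv) added slowly; −78 °C to rt, then 70 °C; work-up with MeOH and pH 5 citrate buffer
Reagents that add atoms: none
Why: LiN(SiMe3)2 removes the only acidic hydrogen (lactone C3–H, the coumarin having none) and the Me3SiCl already present traps the enolate on oxygen, so both C3 epimers of 14 merge into 15, in which the ring-locked ketene acetal C2=C3 and the E-styryl alkene are linked through O1–C6 as an allyl vinyl ether. On warming, a concerted suprafacial [3,3]-sigmatropic shift (Ireland–Claisen rearrangement, the closest known reaction type being the ring contraction of silyl ketene acetals of 6-alkenyl δ-lactones to cyclohex-3-enecarboxylic acids) bonds lactone C3 to the aryl-bearing styryl carbon while the tertiary allylic C6–O1 bond breaks and the alkene moves next to the former carbinol carbon. The cyclohexene is closed by this six-centre pericyclic C–C bond formation, lactone C4 and C5 becoming ring C6 and C5 and the former carbonyl carbon ending as the exocyclic silyl carboxylate of 16, which water cleaves to 17 at work-up. Because the two methylenes tie lactone C3 to C6, only a boat-like transition state shaped like bicyclo[2.2.2]octane is within reach, so the styryl group can meet just one face of the ketene acetal and the R carbinol centre is relayed to quaternary C1 (S). In that array the E geometry turns the aryl group toward the departing O1–C2 bridge, which fixes C2 (S) with aryl cis to the carboxyl. The step needs the pericyclic path to beat ionisation or elimination at the doubly activated C–O bond, which the amine-buffered, Lewis-acid-free and weakly polar medium should secure.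

Step 10
Reactants: 17 (1S,2S)-2-(5,7-dimethoxy-2-oxo-2H-chromen-8-yl)-1,4-dimethylcyclohex-3-ene-1-carboxylic acid
Product: 19 (1S,2S)-2-(5,7-dimethoxy-2-oxo-2H-chromen-8-yl)-1,4-dimethylcyclohex-3-ene-1-carbaldehyde, via acid chloride 18 (not isolated)
Conditions: Me2C=C(Cl)NMe2 (1.1 equiv), CH2Cl2, 0 °C to rt; then THF, LiAlH(OtBu)3 (1.3 equiv), −78 °C
Reagents that add atoms: none
Why: Neutral chloroenamine activation makes the hindered acid chloride without HCl (which could lactonise the acid onto the ring alkene), and partial reduction of the acid chloride by the bulky alkoxyaluminium hydride stops at the aldehyde while leaving the coumarin lactone and the alkene alone, C1 having no hydrogen to epimerise.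

Step 11
Reactants: 19 (1S,2S)-2-(5,7-dimethoxy-2-oxo-2H-chromen-8-yl)-1,4-dimethylcyclohex-3-ene-1-carbaldehyde
Product: 20 8-[(1R,6R)-6-ethenyl-3,6-dimethylcyclohex-2-en-1-yl]-5,7-dimethoxycoumarin
Conditions: MePPh3Br (1.2 equiv), KN(SiMe3)2 (1.15 equiv), THF, 0 °C; ylide added to 19 at −78 °C, then to 0 °C
Reagents that add atoms: methyltriphenylphosphonium bromide, C[P+](c1ccccc1)(c1ccccc1)c1ccccc1.[Br-]
Why: Wittig methylenation, with about one equivalent of ylide added to the substrate in the cold so that it is consumed by the non-enolisable aldehyde, by far the most electrophilic carbonyl, before it can attack the donor-deactivated coumarin.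

Step 12
Reactants: 20 8-[(1R,6R)-6-ethenyl-3,6-dimethylcyclohex-2-en-1-yl]-5,7-dimethoxycoumarin; 13 8-iodo-5,7-dimethoxycoumarin
Product: 21 8-[(1R,6R)-6-[(E)-2-(5,7-dimethoxy-2-oxo-2H-chromen-8-yl)ethenyl]-3,6-dimethylcyclohex-2-en-1-yl]-5,7-dimethoxy-2H-chromen-2-one (target)
Conditions: Pd(OAc)2 (10 mol %), P(o-tol)3 (20 mol %), Ag2CO3 (1.0 equiv), DMF, 90 °C
Reagents that add atoms: none
Why: Mizoroki–Heck arylation of a vinyl group on a quaternary carbon, where aryl adds to the terminal carbon, β-hydride elimination is possible only toward the benzylic carbon and gives the E-styryl, and the silver salt speeds alkene binding and suppresses palladium hydride re-addition that could move the ring alkene or disturb C2.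

Compound list
1 | (R)-(−)-linalool, (3R)-3,7-dimethylocta-1,6-dien-3-ol | C=C[C@](C)(O)CCC=C(C)C | starting material
2 | (4R)-4-hydroxy-4-methylhex-5-enal | O=CCC[C@@](C)(O)C=C | intermediate (not isolated)
3 | (5R)-5-methyl-5-vinyltetrahydrofuran-2-ol, anomer mixture | OC1CC[C@](C)(C=C)O1 | intermediate
4 | (3R)-7-methoxy-3-methylhepta-1,6-dien-3-ol, E/Z mixture | COC=CCC[C@@](C)(O)C=C | intermediate
5 | (5R)-5-hydroxy-5-methylhept-6-enal | O=CCCC[C@@](C)(O)C=C | intermediate (not isolated)
6 | (6R)-6-methyl-6-vinyltetrahydropyran-2-ol, anomer mixture | OC1CCC[C@](C)(C=C)O1 | intermediate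
7 | (R)-6-methyl-6-vinyltetrahydropyran-2-one | O=C1CCC[C@](C)(C=C)O1 | intermediate
8 | lithium enolate of 7 | [Li]OC1=CCC[C@](C)(C=C)O1 | intermediate (not isolated)
9 | (6R)-3,6-dimethyl-6-vinyltetrahydropyran-2-one, C3 epimer mixture | O=C1C(C)CC[C@](C)(C=C)O1 | intermediate
10 | 2-hydroxy-4,6-dimethoxybenzaldehyde | COc1cc(OC)c(C=O)c(O)c1 | starting material
11 | 2-hydroxy-3-iodo-4,6-dimethoxybenzaldehyde | COc1cc(OC)c(C=O)c(O)c1I | intermediate
12 | 2-formyl-6-iodo-3,5-dimethoxyphenyl (triphenylphosphoranylidene)acetate | COc1cc(OC)c(C=O)c(OC(=O)C=P(c2ccccc2)(c2ccccc2)c2ccccc2)c1I | intermediate (not isolated)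
13 | 8-iodo-5,7-dimethoxycoumarin (used in steps 8 and 12) | COc1cc(OC)c2ccc(=O)oc2c1I | intermediate
14 | (6R)-6-[(E)-2-(5,7-dimethoxy-2-oxo-2H-chromen-8-yl)ethenyl]-3,6-dimethyltetrahydropyran-2-one, C3 epimer mixture | O=C1C(C)CC[C@](C)(/C=C/c2c(OC)cc(OC)c3ccc(=O)oc23)O1 | intermediate
15 | 8-[(E)-2-[(2R)-2,5-dimethyl-6-(trimethylsilyloxy)-3,4-dihydro-2H-pyran-2-yl]ethenyl]-5,7-dimethoxycoumarin | C[Si](C)(C)OC1=C(C)CC[C@](C)(/C=C/c2c(OC)cc(OC)c3ccc(=O)oc23)O1 | intermediate (not isolated)
16 | trimethylsilyl (1S,2S)-2-(5,7-dimethoxy-2-oxo-2H-chromen-8-yl)-1,4-dimethylcyclohex-3-ene-1-carboxylate | C[Si](C)(C)OC(=O)[C@@]1(C)CCC(C)=C[C@H]1c1c(OC)cc(OC)c2ccc(=O)oc12 | intermediate (not isolated)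
17 | (1S,2S)-2-(5,7-dimethoxy-2-oxo-2H-chromen-8-yl)-1,4-dimethylcyclohex-3-ene-1-carboxylic acid, aryl cis to carboxyl | OC(=O)[C@@]1(C)CCC(C)=C[C@H]1c1c(OC)cc(OC)c2ccc(=O)oc12 | intermediate
18 | (1S,2S)-2-(5,7-dimethoxy-2-oxo-2H-chromen-8-yl)-1,4-dimethylcyclohex-3-ene-1-carbonyl chloride | ClC(=O)[C@@]1(C)CCC(C)=C[C@H]1c1c(OC)cc(OC)c2ccc(=O)oc12 | intermediate (not isolated)
19 | (1S,2S)-2-(5,7-dimethoxy-2-oxo-2H-chromen-8-yl)-1,4-dimethylcyclohex-3-ene-1-carbaldehyde | O=C[C@@]1(C)CCC(C)=C[C@H]1c1c(OC)cc(OC)c2ccc(=O)oc12 | intermediate
20 | 8-[(1R,6R)-6-ethenyl-3,6-dimethylcyclohex-2-en-1-yl]-5,7-dimethoxycoumarin | C=C[C@@]1(C)CCC(C)=C[C@H]1c1c(OC)cc(OC)c2ccc(=O)oc12 | intermediate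
21 | 8-[(1R,6R)-6-[(E)-2-(5,7-dimethoxy-2-oxo-2H-chromen-8-yl)ethenyl]-3,6-dimethylcyclohex-2-en-1-yl]-5,7-dimethoxy-2H-chromen-2-one | COc1cc(OC)c2ccc(=O)oc2c1/C=C/[C@@]1(C)CCC(C)=C[C@H]1c1c(OC)cc(OC)c2ccc(=O)oc12 | target

Total step count: 12. Longest linear sequence: 10 steps (1 to 21 through steps 1–5 and 8–12). Steps 6 and 7 form the short side branch to 13.

Steps most likely to fail

(a) Step 9.
- What may go wrong: heterolysis of the tertiary, allylic, aryl-conjugated C–O bond may outrun the pericyclic shift. That would lead to elimination, or to ion-pair recombination with eroded chirality transfer. Alternatively the crowded boat transition state may be so slow that the ketene acetal is lost by hydrolysis.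
- Fallback: it sets out from 13 and comes back at 19, replacing the sigmatropic ring transposition by a cycloaddition.
- Mizoroki–Heck coupling of 13 with 2-methylbut-3-en-2-ol (Pd(OAc)2, n-Bu4NCl, NaHCO3, DMF, 80 °C) should give the tertiary alcohol 8-[(E)-3-hydroxy-3-methylbut-1-enyl]-5,7-dimethoxycoumarin F1.
- Dehydration with catalytic pyridinium p-toluenesulfonate in warm toluene should give the diene 8-[(E)-3-methylbuta-1,3-dienyl]-5,7-dimethoxycoumarin F2, which is used at once because it tends to dimerise.
- An enantioselective Diels–Alder reaction of F2 with excess methacrolein at −78 to −40 °C follows. The catalyst is the oxazaborolidinium salt made from one enantiomer of 3,3-diphenyl-1-(2-methylphenyl)tetrahydro-1H,3H-pyrrolo[1,2-c][1,3,2]oxazaborole and (CF3SO2)2NH.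
- The aryl group at the diene terminus and the methyl group at the inner position direct the same regiochemistry. The endo orientation of the formyl group places it cis to the aryl group, so the adduct is 19. The catalyst enantiomer is chosen by correlation with the required sense.

(b) Step 8.
- What may go wrong: zerovalent palladium may ionise the allylic lactone, or β-carboxylate elimination from the σ-alkylpalladium intermediate may compete with β-hydride elimination.
- Fallback: it sets out from 9 and comes back at 14, and removes the leaving group before the coupling.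
- Saponification of 9 with KOH (1.0 equiv, THF–H2O) gives (5R)-5-hydroxy-2,5-dimethylhept-6-enoic acid F3, kept as its potassium salt.
- Mizoroki–Heck arylation of this tertiary allylic alcohol with 13 (Pd(OAc)2, n-Bu4NCl, KHCO3, DMF, 80 °C) is a well-established substrate class. It should give (5R,6E)-7-(5,7-dimethoxy-2-oxo-2H-chromen-8-yl)-5-hydroxy-2,5-dimethylhept-6-enoic acid F4, again as the salt.
- Without any acidification, Yamaguchi lactonisation (2,4,6-trichlorobenzoyl chloride, Et3N, then DMAP, toluene, rt) closes the δ-lactone 14.

(c) Step 12.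
- What may go wrong: migratory insertion may be too slow, because the vinyl group stands on a quaternary carbon beside a cis aryl group and the aryl iodide is substituted at both ortho positions. Reductive deiodination, homocoupling and catalyst decay could then take over.
- Fallback: it sets out from 19 and comes back at 21, replacing insertion by transmetalation.
- Takai–Utimoto olefination of 19 with Cl2CHB(pin), CrCl2 and LiI in THF at rt should give 8-[(1R,6R)-3,6-dimethyl-6-[(E)-2-(4,4,5,5-tetramethyl-1,3,2-dioxaborolan-2-yl)ethenyl]cyclohex-2-en-1-yl]-5,7-dimethoxycoumarin F5. This reaction is aldehyde-selective and E-selective for hindered aldehydes.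
- Suzuki–Miyaura coupling of F5 with 13 (Pd(PPh3)4, K3PO4, dioxane–H2O, 80 °C) gives 21 with retention of the E geometry.

Further compounds
F1 | step 9 | 8-[(E)-3-hydroxy-3-methylbut-1-enyl]-5,7-dimethoxycoumarin | CC(C)(O)/C=C/c1c(OC)cc(OC)c2ccc(=O)oc12
F2 | step 9 | 8-[(E)-3-methylbuta-1,3-dienyl]-5,7-dimethoxycoumarin | C=C(C)/C=C/c1c(OC)cc(OC)c2ccc(=O)oc12
F3 | step 8 | (5R)-5-hydroxy-2,5-dimethylhept-6-enoic acid (handled as potassium salt) | OC(=O)C(C)CC[C@@](C)(O)C=C
F4 | step 8 | (5R,6E)-7-(5,7-dimethoxy-2-oxo-2H-chromen-8-yl)-5-hydroxy-2,5-dimethylhept-6-enoic acid (handled as potassium salt) | OC(=O)C(C)CC[C@@](C)(O)/C=C/c1c(OC)cc(OC)c2ccc(=O)oc12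
F5 | step 12 | 8-[(1R,6R)-3,6-dimethyl-6-[(E)-2-(4,4,5,5-tetramethyl-1,3,2-dioxaborolan-2-yl)ethenyl]cyclohex-2-en-1-yl]-5,7-dimethoxycoumarin | CC1(C)OB(/C=C/[C@@]2(C)CCC(C)=C[C@H]2c2c(OC)cc(OC)c3ccc(=O)oc23)OC1(C)C
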